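**Strategy.** In tetralin numbering, C1 is a doubly benzylic methine bonded to C8a of ring A and to the carbon para to OH of the 4-hydroxy-3,5-dimethoxyphenyl ring, so it is traced back to an aldehyde carbon. In one Lewis-acid operation the formyl carbon of a 4-arylbutanal alkylates ring A at C8a, closing ring B, and the resulting 1-tetralyl cation then arylates 2,6-dimethoxyphenol trans to the C2 arm. The precursor is the (2S,3S)-butanal carrying the ring A aryl at C4, a benzyloxymethyl group at C3 and a silyloxymethyl group at C2. C3 comes from asymmetric hydrogenation of a Stobbe half-ester and C2 from an auxiliary-controlled hydroxymethylation.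

Key step: step 10

Remark (abbreviations): Ar = 4-(benzyloxy)-3,5-dimethoxyphenyl, Bn = benzyl, TBDPS = tert-butyldiphenylsilyl; ring A is the fused arene C4a–C8a, ring B the carbocycle.

Remark (configuration): the target is (1R,2S,3S) with the C1 aryl, the C2 arm and the C3 arm mutually trans. This requires the (2S,3S) aldehyde 18, whose two oxymethyl arms are syn when C1–C4 is drawn zigzag. A trans-hydroxymethylated β-benzyl-γ-butyrolactone gives this isomer only if its hydroxymethyl carbon, not its carbonyl carbon, becomes the formyl group; the other assignment gives the 2,3-anti aldehyde and a 2,3-cis tetralin. C2 is therefore set by reagent control in step 6.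

Remark (sulfate): the target is drawn as the free hydrogen sulfate; 25 and 26 are handled as sodium salts and the acid form is released on an acid ion-exchange resin at the end.

**Step 1**
Reactants: 1 syringaldehyde
Product: 2 4-(benzyloxy)-3,5-dimethoxybenzaldehyde
Conditions: BnBr, K2CO3, DMF, 60 °C
Reagents that add atoms: benzyl bromide, BrCc1ccccc1
Why: Williamson ether synthesis on the acidic 2,6-dimethoxyphenol should be clean and installs a phenol protecting group that lasts until the final hydrogenolysis.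

**Step 2**
Reactants: 2 4-(benzyloxy)-3,5-dimethoxybenzaldehyde; 3 dimethyl succinate
Product: 5 (E)-4-Ar-3-(methoxycarbonyl)but-3-enoic acid, via Stobbe lactone ester 4 (not isolated)
Conditions: NaOMe, MeOH, reflux; then aq HCl
Reagents that add atoms: none
Why: Stobbe condensation (aldol addition, lactonisation to the paraconate 4, E1cB ring opening) should give the half-ester with the free acid on the CH2 arm and the usual E geometry.

**Step 3**
Reactants: 5 (E)-4-Ar-3-(methoxycarbonyl)but-3-enoic acid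
Product: 6 (S)-4-Ar-3-(methoxycarbonyl)butanoic acid
Conditions: [Rh(cod)((R,R)-Et-DuPhos)]BF4 (cat.), H2 (5 bar), NaOMe (10 mol%), MeOH, 25 °C
Reagents that add atoms: none
Why: [Rh(cod)(Et-DuPhos)]BF4-catalysed asymmetric hydrogenation of Stobbe-type itaconate half-esters is established and should reduce the carboxylate-bound alkene from one face to set the future C3 as S without touching the aryl benzyl ether, the ligand antipode being exchanged if an aliquot of lactone 8 drawn in step 4 shows the opposite sign of rotation.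

**Step 4**
Reactants: 6 (S)-4-Ar-3-(methoxycarbonyl)butanoic acid
Product: 10 (S)-4-Ar-3-[(benzyloxy)methyl]butanoic acid, via hydroxy acid 7 (not isolated), via lactone 8 (not isolated), via benzyl ester 9 (not isolated)
Conditions: KOH (1 equiv), EtOH; CaCl2, NaBH4, −10 °C to rt; 3 M HCl, extraction into toluene, azeotropic drying; KOH (powder), BnBr, toluene, reflux; KOH, MeOH–H2O, reflux; HCl
Reagents that add atoms: benzyl bromide, BrCc1ccccc1; potassium hydroxide, [K+].[OH-]
Why: in this telescoped chemoselective ester reduction and Williamson etherification, Ca(BH4)2 should reduce the methyl ester but not the carboxylate, acidification closes γ-lactone 8, which is carried on as its crude toluene solution, and powdered KOH then reopens the ring so that double benzylation and saponification of benzyl ester 9 leave an O-benzyl acid that cannot relactonise, the stereocentre being β to the carboxyl and never enolisable.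

**Step 5**
Reactants: 10 (S)-4-Ar-3-[(benzyloxy)methyl]butanoic acid; 11 (R)-4-benzyloxazolidin-2-one
Product: 13 (R)-4-benzyl-3-{(S)-4-Ar-3-[(benzyloxy)methyl]butanoyl}oxazolidin-2-one, via mixed anhydride 12 (not isolated)
Conditions: t-BuCOCl, Et3N, THF, −20 °C; then LiCl, 11, −20 °C to rt
Reagents that add atoms: none
Why: mixed-anhydride N-acylation of the oxazolidinone is a standard way to attach the auxiliary that will control C2.

**Step 6**
Reactants: 13 (R)-4-benzyl-3-{(S)-4-Ar-3-[(benzyloxy)methyl]butanoyl}oxazolidin-2-one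
Product: 15 (R)-4-benzyl-3-{(2S,3S)-4-Ar-3-[(benzyloxy)methyl]-2-(hydroxymethyl)butanoyl}oxazolidin-2-one, via trichlorotitanium enolate 14 (not isolated)
Conditions: TiCl4, i-Pr2NEt, CH2Cl2, 0 °C; then 1,3,5-trioxane, TiCl4, 0 °C; aq NH4Cl
Reagents that add atoms: 1,3,5-trioxane, C1OCOCO1
Why: in this Evans-type titanium-enolate hydroxymethylation the chelated (Z)-enolate 14 is attacked by TiCl4-activated formaldehyde on the face away from the oxazolidinone benzyl group, which with the (R)-auxiliary sets C2 as S (arms syn) and should override the weak bias of the β-stereocentre.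

**Step 7**
Reactants: 15 (R)-4-benzyl-3-{(2S,3S)-4-Ar-3-[(benzyloxy)methyl]-2-(hydroxymethyl)butanoyl}oxazolidin-2-one
Product: 16 (R)-4-benzyl-3-{(2S,3S)-4-Ar-3-[(benzyloxy)methyl]-2-[(TBDPS-oxy)methyl]butanoyl}oxazolidin-2-one
Conditions: TBDPSCl, imidazole, DMF, rt
Reagents that add atoms: tert-butyl(chloro)diphenylsilane, CC(C)(C)[Si](Cl)(c1ccccc1)c1ccccc1
Why: standard silylation of the primary alcohol gives a bulky, Lewis-acid-tolerant ether that is the only fluoride-labile group in the molecule.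

**Step 8**
Reactants: 16 (R)-4-benzyl-3-{(2S,3S)-4-Ar-3-[(benzyloxy)methyl]-2-[(TBDPS-oxy)methyl]butanoyl}oxazolidin-2-one
Product: 17 (2R,3S)-4-Ar-3-[(benzyloxy)methyl]-2-[(TBDPS-oxy)methyl]butan-1-ol
Conditions: LiBH4, MeOH (1 equiv), THF, 0 °C; aq NH4Cl
Reagents that add atoms: none
Why: LiBH4 reductively cleaves the imide at the exocyclic carbonyl to the primary alcohol and returns the auxiliary, and at 0 °C no 1,3-silyl shift between the two C2 carbinols (which would invert C2) is expected.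

**Step 9**
Reactants: 17 (2R,3S)-4-Ar-3-[(benzyloxy)methyl]-2-[(TBDPS-oxy)methyl]butan-1-ol
Product: 18 (2S,3S)-4-Ar-3-[(benzyloxy)methyl]-2-[(TBDPS-oxy)methyl]butanal
Conditions: Dess–Martin periodinane, CH2Cl2, 0 °C to rt; used crude at once
Reagents that add atoms: none
Why: Dess–Martin oxidation is non-basic and should give the α-branched aldehyde without epimerisation or β-elimination of silanol.

**Step 10**
Reactants: 18 (2S,3S)-4-Ar-3-[(benzyloxy)methyl]-2-[(TBDPS-oxy)methyl]butanal; 19 2,6-dimethoxyphenol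
Product: 22 4-[(1R,2S,3S)-7-(benzyloxy)-3-[(benzyloxy)methyl]-2-[(TBDPS-oxy)methyl]-6,8-dimethoxy-1,2,3,4-tetrahydronaphthalen-1-yl]-2,6-dimethoxyphenol, via tetralol 20 (not isolated), via tetralyl cation 21 (not isolated)
Conditions: BF3·OEt2 (2.5 equiv), CH2Cl2 (0.02 M), −78 °C; 19 (2 equiv) added slowly, −78 to −20 °C; aq NaHCO3
Reagents that add atoms: none
Why: BF3 activates the formyl group, the ring A carbon ortho to the side chain (para to one methoxyl, ortho to the other; both ortho positions are equivalent) attacks it, and the boron-bound 1-tetralol 20 ionises to the ortho,para-dimethoxy-stabilised benzylic cation 21, which 19 captures through its carbon para to OH with loss of a proton. The closest known reaction types are the acid-mediated cyclisation of 4-arylbutanals to 1-tetralyl cations and the double Friedel–Crafts arylation of aldehydes to triarylmethanes. Ring B closes in a 6-exo-trig Friedel–Crafts hydroxyalkylation, C1–C8a being the ring-forming bond. C1 is the only new stereocentre and is set by substrate control from C2: in the half-chair cation the CH2OTBDPS group lies pseudo-equatorial beside the cationic centre and 19 adds to the opposite face, giving the 1,2-trans (1R) isomer, which is also the more stable one if the arylation is reversible. The step needs ring closure before intermolecular arylation (six-membered tether, high dilution, slow addition of 19), para attack on 19 (OH is the strongest donor and both its ortho positions carry methoxyl) and an unchanged C2 (low temperature, no base, fast closure of the α-branched aldehyde).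

**Step 11**
Reactants: 22 4-[(1R,2S,3S)-7-(benzyloxy)-3-[(benzyloxy)methyl]-2-[(TBDPS-oxy)methyl]-6,8-dimethoxy-1,2,3,4-tetrahydronaphthalen-1-yl]-2,6-dimethoxyphenol
Product: 23 (1R,2S,3S)-7-(benzyloxy)-1-Ar-3-[(benzyloxy)methyl]-2-[(TBDPS-oxy)methyl]-6,8-dimethoxy-1,2,3,4-tetrahydronaphthalene
Conditions: BnBr, K2CO3, DMF, rt
Reagents that add atoms: benzyl bromide, BrCc1ccccc1
Why: Williamson benzylation masks the new phenol so that only the C2 carbinol is sulfated later and all three benzyl ethers fall in one final operation.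

**Step 12**
Reactants: 23 (1R,2S,3S)-7-(benzyloxy)-1-Ar-3-[(benzyloxy)methyl]-2-[(TBDPS-oxy)methyl]-6,8-dimethoxy-1,2,3,4-tetrahydronaphthalene
Product: 24 [(1R,2S,3S)-7-(benzyloxy)-1-Ar-3-[(benzyloxy)methyl]-6,8-dimethoxy-1,2,3,4-tetrahydronaphthalen-2-yl]methanol
Conditions: Bu4NF, AcOH (1:1), THF, rt
Reagents that add atoms: none
Why: buffered fluoride cleaves the Si–O bond selectively and benzyl ethers are inert to it.

**Step 13**
Reactants: 24 [(1R,2S,3S)-7-(benzyloxy)-1-Ar-3-[(benzyloxy)methyl]-6,8-dimethoxy-1,2,3,4-tetrahydronaphthalen-2-yl]methanol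
Product: 25 [(1R,2S,3S)-7-(benzyloxy)-1-Ar-3-[(benzyloxy)methyl]-6,8-dimethoxy-1,2,3,4-tetrahydronaphthalen-2-yl]methyl hydrogen sulfate
Conditions: SO3·pyridine, DMF, rt; sodium-form cation-exchange resin
Reagents that add atoms: sulfur trioxide–pyridine complex, O=S(=O)=O.c1ccncc1
Why: O-sulfation of the only free hydroxyl with SO3·pyridine should give the monoalkyl sulfate, which is stable as its sodium salt.

**Step 14**
Reactants: 25 [(1R,2S,3S)-7-(benzyloxy)-1-Ar-3-[(benzyloxy)methyl]-6,8-dimethoxy-1,2,3,4-tetrahydronaphthalen-2-yl]methyl hydrogen sulfate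
Product: 26 [(1R,2S,3S)-7-hydroxy-1-(4-hydroxy-3,5-dimethoxyphenyl)-3-(hydroxymethyl)-6,8-dimethoxy-1,2,3,4-tetrahydronaphthalen-2-yl]methyl hydrogen sulfate (target)
Conditions: H2 (1 atm), 10% Pd/C, MeOH–H2O, rt; then acid-form cation-exchange resin, 0 °C
Reagents that add atoms: none
Why: hydrogenolysis over Pd/C should remove the two aryl and one alkyl benzyl ethers while the monoalkyl sulfate salt and the C1 diarylmethine stay intact.

**Compound list**

1 | syringaldehyde (4-hydroxy-3,5-dimethoxybenzaldehyde) | COc1cc(C=O)cc(OC)c1O | starting material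
2 | 4-(benzyloxy)-3,5-dimethoxybenzaldehyde | COc1cc(C=O)cc(OC)c1OCc1ccccc1 | intermediate
3 | dimethyl succinate | COC(=O)CCC(=O)OC | starting material
4 | methyl 2-Ar-5-oxotetrahydrofuran-3-carboxylate (Stobbe lactone ester, isomer mixture) | COC(=O)C1CC(=O)OC1c1cc(OC)c(OCc2ccccc2)c(OC)c1 | intermediate (not isolated)
5 | (E)-4-Ar-3-(methoxycarbonyl)but-3-enoic acid | OC(=O)C/C(C(=O)OC)=C\c1cc(OC)c(OCc2ccccc2)c(OC)c1 | intermediate
6 | (S)-4-Ar-3-(methoxycarbonyl)butanoic acid | OC(=O)C[C@@H](C(=O)OC)Cc1cc(OC)c(OCc2ccccc2)c(OC)c1 | intermediate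
7 | (S)-4-Ar-3-(hydroxymethyl)butanoic acid (hydroxy acid, present as its salts) | OC(=O)C[C@@H](CO)Cc1cc(OC)c(OCc2ccccc2)c(OC)c1 | intermediate (not isolated)
8 | (S)-4-(Ar-methyl)dihydrofuran-2(3H)-one (lactone, carried on as a crude toluene solution) | O=C1C[C@H](Cc2cc(OC)c(OCc3ccccc3)c(OC)c2)CO1 | intermediate (not isolated)
9 | benzyl (S)-4-Ar-3-[(benzyloxy)methyl]butanoate | O=C(OCc1ccccc1)C[C@@H](COCc1ccccc1)Cc1cc(OC)c(OCc2ccccc2)c(OC)c1 | intermediate (not isolated)
10 | (S)-4-Ar-3-[(benzyloxy)methyl]butanoic acid | OC(=O)C[C@@H](COCc1ccccc1)Cc1cc(OC)c(OCc2ccccc2)c(OC)c1 | intermediate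
11 | (R)-4-benzyloxazolidin-2-one | O=C1N[C@H](Cc2ccccc2)CO1 | starting material
12 | mixed anhydride of 10 with pivalic acid | CC(C)(C)C(=O)OC(=O)C[C@@H](COCc1ccccc1)Cc1cc(OC)c(OCc2ccccc2)c(OC)c1 | intermediate (not isolated)
13 | (R)-4-benzyl-3-{(S)-4-Ar-3-[(benzyloxy)methyl]butanoyl}oxazolidin-2-one | O=C1OC[C@@H](Cc2ccccc2)N1C(=O)C[C@@H](COCc1ccccc1)Cc1cc(OC)c(OCc2ccccc2)c(OC)c1 | intermediate
14 | trichlorotitanium (Z)-enolate of 13 | Cl[Ti](Cl)(Cl)O/C(=C\[C@@H](COCc1ccccc1)Cc1cc(OC)c(OCc2ccccc2)c(OC)c1)N1[C@H](Cc2ccccc2)COC1=O | intermediate (not isolated)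
15 | (R)-4-benzyl-3-{(2S,3S)-4-Ar-3-[(benzyloxy)methyl]-2-(hydroxymethyl)butanoyl}oxazolidin-2-one | O=C1OC[C@@H](Cc2ccccc2)N1C(=O)[C@H](CO)[C@@H](COCc1ccccc1)Cc1cc(OC)c(OCc2ccccc2)c(OC)c1 | intermediate
16 | (R)-4-benzyl-3-{(2S,3S)-4-Ar-3-[(benzyloxy)methyl]-2-[(TBDPS-oxy)methyl]butanoyl}oxazolidin-2-one | O=C1OC[C@@H](Cc2ccccc2)N1C(=O)[C@H](CO[Si](c1ccccc1)(c1ccccc1)C(C)(C)C)[C@@H](COCc1ccccc1)Cc1cc(OC)c(OCc2ccccc2)c(OC)c1 | intermediate
17 | (2R,3S)-4-Ar-3-[(benzyloxy)methyl]-2-[(TBDPS-oxy)methyl]butan-1-ol | OC[C@H](CO[Si](c1ccccc1)(c1ccccc1)C(C)(C)C)[C@@H](COCc1ccccc1)Cc1cc(OC)c(OCc2ccccc2)c(OC)c1 | intermediate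
18 | (2S,3S)-4-Ar-3-[(benzyloxy)methyl]-2-[(TBDPS-oxy)methyl]butanal (key-step precursor) | O=C[C@H](CO[Si](c1ccccc1)(c1ccccc1)C(C)(C)C)[C@@H](COCc1ccccc1)Cc1cc(OC)c(OCc2ccccc2)c(OC)c1 | intermediate
19 | 2,6-dimethoxyphenol | COc1cccc(OC)c1O | starting material
20 | (2S,3S)-7-(benzyloxy)-3-[(benzyloxy)methyl]-2-[(TBDPS-oxy)methyl]-6,8-dimethoxy-1,2,3,4-tetrahydronaphthalen-1-ol (C1 epimers, boron-bound) | OC2c3c(cc(OC)c(OCc4ccccc4)c3OC)C[C@H](COCc5ccccc5)[C@H]2CO[Si](c6ccccc6)(c7ccccc7)C(C)(C)C | intermediate (not isolated)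
21 | 1-tetralyl cation derived from 20 | [CH+]2c3c(cc(OC)c(OCc4ccccc4)c3OC)C[C@H](COCc5ccccc5)[C@H]2CO[Si](c6ccccc6)(c7ccccc7)C(C)(C)C | intermediate (not isolated)
22 | 4-[(1R,2S,3S)-7-(benzyloxy)-3-[(benzyloxy)methyl]-2-[(TBDPS-oxy)methyl]-6,8-dimethoxy-1,2,3,4-tetrahydronaphthalen-1-yl]-2,6-dimethoxyphenol (key-step product) | COc1cc(cc(OC)c1O)[C@@H]2c3c(cc(OC)c(OCc4ccccc4)c3OC)C[C@H](COCc5ccccc5)[C@H]2CO[Si](c6ccccc6)(c7ccccc7)C(C)(C)C | intermediate
23 | (1R,2S,3S)-7-(benzyloxy)-1-Ar-3-[(benzyloxy)methyl]-2-[(TBDPS-oxy)methyl]-6,8-dimethoxy-1,2,3,4-tetrahydronaphthalene | COc1cc(cc(OC)c1OCc8ccccc8)[C@@H]2c3c(cc(OC)c(OCc4ccccc4)c3OC)C[C@H](COCc5ccccc5)[C@H]2CO[Si](c6ccccc6)(c7ccccc7)C(C)(C)C | intermediate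
24 | [(1R,2S,3S)-7-(benzyloxy)-1-Ar-3-[(benzyloxy)methyl]-6,8-dimethoxy-1,2,3,4-tetrahydronaphthalen-2-yl]methanol | COc1cc(cc(OC)c1OCc8ccccc8)[C@@H]2c3c(cc(OC)c(OCc4ccccc4)c3OC)C[C@H](COCc5ccccc5)[C@H]2CO | intermediate
25 | [(1R,2S,3S)-7-(benzyloxy)-1-Ar-3-[(benzyloxy)methyl]-6,8-dimethoxy-1,2,3,4-tetrahydronaphthalen-2-yl]methyl hydrogen sulfate | COc1cc(cc(OC)c1OCc8ccccc8)[C@@H]2c3c(cc(OC)c(OCc4ccccc4)c3OC)C[C@H](COCc5ccccc5)[C@H]2COS(=O)(=O)O | intermediate
26 | [(1R,2S,3S)-7-hydroxy-1-(4-hydroxy-3,5-dimethoxyphenyl)-3-(hydroxymethyl)-6,8-dimethoxy-1,2,3,4-tetrahydronaphthalen-2-yl]methyl hydrogen sulfate | COc1cc([C@@H]2c3c(cc(OC)c(O)c3OC)C[C@H](CO)[C@H]2COS(=O)(=O)O)cc(OC)c1O | target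

**Totals.** Total step count: 14. Longest linear sequence: 14 steps from syringaldehyde (3, 11 and 19 are bought).

**Steps most likely to fail**

Step 10 (key step). The aldehyde may be arylated by two molecules of 19 before the ring closes. C2 may lose its configuration by enolisation of 18, or by proton loss from cation 21 and re-protonation. Compound 19 may add to the face cis to the C2 arm. The cation may be trapped by the ether oxygen of the C3 arm. The fallback sets out from aldehyde 18, brings in the pendant ring as a carbon nucleophile and closes ring B afterwards. Commercial 4-bromo-2,6-dimethoxyphenol is benzylated (BnBr, K2CO3, DMF) to 2-(benzyloxy)-5-bromo-1,3-dimethoxybenzene F1. This is converted with Mg in THF into [4-(benzyloxy)-3,5-dimethoxyphenyl]magnesium bromide F2, which is added to 18 at −78 °C to give (2S,3S)-1,4-bis-Ar-3-[(benzyloxy)methyl]-2-[(TBDPS-oxy)methyl]butan-1-ol F3 as a mixture of C1 epimers. BF3·OEt2 or CF3CO2H in CH2Cl2 then ionises the carbinol and ring A closes on the diarylmethyl cation, the classical 1,2-trans-selective cyclolignan Friedel–Crafts closure. This gives tris-benzyl ether 23 directly, where the route is rejoined at step 12.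

Step 6. A benzyl ether may be cleaved or ring A hydroxymethylated under TiCl4, the β-branched enolate may react sluggishly, or facial control may be poor. The fallback sets out from lactone 8, which is isolated for this purpose by stopping step 4 after the acid work-up, and uses substrate control in the ring, with the hydroxymethyl carbon destined to become the formyl carbon. Deprotonation with LiN(i-Pr)2 in THF at −78 °C followed by monomeric formaldehyde should give (3R,4S)-4-(Ar-methyl)-3-(hydroxymethyl)dihydrofuran-2(3H)-one F4, the new group entering trans to the benzyl group. Silylation (t-BuMe2SiCl, imidazole) gives (3R,4S)-4-(Ar-methyl)-3-{[(tert-butyldimethylsilyl)oxy]methyl}dihydrofuran-2(3H)-one F5. AlMe3 and MeNH(OMe)·HCl open the lactone to (2R,3S)-4-Ar-2-{[(tert-butyldimethylsilyl)oxy]methyl}-3-(hydroxymethyl)-N-methoxy-N-methylbutanamide F6. Benzyl 2,2,2-trichloroacetimidate with catalytic CF3SO3H gives (2R,3S)-4-Ar-3-[(benzyloxy)methyl]-2-{[(tert-butyldimethylsilyl)oxy]methyl}-N-methoxy-N-methylbutanamide F7. Reduction with i-Bu2AlH at −78 °C gives (2R,3S)-4-Ar-3-[(benzyloxy)methyl]-2-{[(tert-butyldimethylsilyl)oxy]methyl}butanal F8, which is reduced in the same pot with NaBH4 to (2S,3S)-4-Ar-3-[(benzyloxy)methyl]-2-{[(tert-butyldimethylsilyl)oxy]methyl}butan-1-ol F9. TBDPSCl and imidazole give (2R,3S)-4-Ar-3-[(benzyloxy)methyl]-2-{[(tert-butyldimethylsilyl)oxy]methyl}-1-(TBDPS-oxy)butane F10. Pyridinium p-toluenesulfonate in MeOH then removes the primary tert-butyldimethylsilyl ether selectively and gives alcohol 17, where the route is rejoined at step 9.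

Step 13. Sulfation of the hindered, neopentyl-like carbinol may be incomplete, or the sulfate may be lost by acid-catalysed solvolysis during work-up and chromatography. The fallback sets out from alcohol 24 and carries the sulfate as a neutral diester. Reaction with 1,2-dimethyl-3-[(2,2,2-trichloroethoxy)sulfonyl]imidazolium triflate and 1,2-dimethylimidazole in CH2Cl2 gives 2,2,2-trichloroethyl [(1R,2S,3S)-7-(benzyloxy)-1-Ar-3-[(benzyloxy)methyl]-6,8-dimethoxy-1,2,3,4-tetrahydronaphthalen-2-yl]methyl sulfate F11, which can be purified on silica. Zn dust and HCO2NH4 in MeOH then remove the trichloroethyl group by reductive fragmentation and give monoester 25, where the route is rejoined at step 14.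

**Further compounds**

F1 | step 10 | 2-(benzyloxy)-5-bromo-1,3-dimethoxybenzene | COc1cc(Br)cc(OC)c1OCc1ccccc1
F2 | step 10 | [4-(benzyloxy)-3,5-dimethoxyphenyl]magnesium bromide | COc1cc([Mg]Br)cc(OC)c1OCc1ccccc1
F3 | step 10 | (2S,3S)-1,4-bis-Ar-3-[(benzyloxy)methyl]-2-[(TBDPS-oxy)methyl]butan-1-ol (C1 epimers) | OC(c1cc(OC)c(OCc2ccccc2)c(OC)c1)[C@H](CO[Si](c1ccccc1)(c1ccccc1)C(C)(C)C)[C@@H](COCc1ccccc1)Cc1cc(OC)c(OCc2ccccc2)c(OC)c1
F4 | step 6 | (3R,4S)-4-(Ar-methyl)-3-(hydroxymethyl)dihydrofuran-2(3H)-one | O=C1[C@@H](CO)[C@H](Cc2cc(OC)c(OCc3ccccc3)c(OC)c2)CO1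
F5 | step 6 | (3R,4S)-4-(Ar-methyl)-3-{[(tert-butyldimethylsilyl)oxy]methyl}dihydrofuran-2(3H)-one | O=C1[C@@H](CO[Si](C)(C)C(C)(C)C)[C@H](Cc2cc(OC)c(OCc3ccccc3)c(OC)c2)CO1
F6 | step 6 | (2R,3S)-4-Ar-2-{[(tert-butyldimethylsilyl)oxy]methyl}-3-(hydroxymethyl)-N-methoxy-N-methylbutanamide | CON(C)C(=O)[C@@H](CO[Si](C)(C)C(C)(C)C)[C@@H](CO)Cc1cc(OC)c(OCc2ccccc2)c(OC)c1
F7 | step 6 | (2R,3S)-4-Ar-3-[(benzyloxy)methyl]-2-{[(tert-butyldimethylsilyl)oxy]methyl}-N-methoxy-N-methylbutanamide | CON(C)C(=O)[C@@H](CO[Si](C)(C)C(C)(C)C)[C@@H](COCc1ccccc1)Cc1cc(OC)c(OCc2ccccc2)c(OC)c1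
F8 | step 6 | (2R,3S)-4-Ar-3-[(benzyloxy)methyl]-2-{[(tert-butyldimethylsilyl)oxy]methyl}butanal | O=C[C@@H](CO[Si](C)(C)C(C)(C)C)[C@@H](COCc1ccccc1)Cc1cc(OC)c(OCc2ccccc2)c(OC)c1
F9 | step 6 | (2S,3S)-4-Ar-3-[(benzyloxy)methyl]-2-{[(tert-butyldimethylsilyl)oxy]methyl}butan-1-ol | OC[C@@H](CO[Si](C)(C)C(C)(C)C)[C@@H](COCc1ccccc1)Cc1cc(OC)c(OCc2ccccc2)c(OC)c1
F10 | step 6 | (2R,3S)-4-Ar-3-[(benzyloxy)methyl]-2-{[(tert-butyldimethylsilyl)oxy]methyl}-1-(TBDPS-oxy)butane | CC(C)(C)[Si](c1ccccc1)(c1ccccc1)OC[C@@H](CO[Si](C)(C)C(C)(C)C)[C@@H](COCc1ccccc1)Cc1cc(OC)c(OCc2ccccc2)c(OC)c1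
F11 | step 13 | 2,2,2-trichloroethyl [(1R,2S,3S)-7-(benzyloxy)-1-Ar-3-[(benzyloxy)methyl]-6,8-dimethoxy-1,2,3,4-tetrahydronaphthalen-2-yl]methyl sulfate | COc1cc(cc(OC)c1OCc8ccccc8)[C@@H]2c3c(cc(OC)c(OCc4ccccc4)c3OC)C[C@H](COCc5ccccc5)[C@H]2COS(=O)(=O)OCC(Cl)(Cl)Cl
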